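**Retrosynthetic overview** (labdane numbering; ring A = C1–C5/C10, ring B = C5–C10)

1. Late stage: the two carboxyls come from a tert-butyl ester (C4 carboxyl) and a silyl-protected allylic alcohol (C15); 2-OH comes from the C2 ketone, itself from a C1=C2 alkene; C8=CH2 comes from the C8 ketone 24.
2. Key disconnection C9–C10: a Claisen rearrangement contracts the eight-membered alkylidene-oxocane ring of 23 (O, C8, C7, C6, C5, C10, C1, C2) to six-membered ring B; 23 comes from bridged lactone 17 and gem-dibromide 22 (C9, C11–C16) by Takai–Utimoto alkylidenation.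
3. Enabling feature: on cyclohexene ring A the allylic C2–O bond and the three-carbon arm on C5 are cis-1,4 across C1=C10, so the C8 enol ether can bridge them; C9 is then held under C10 on the C6 face (cis ring fusion), and the Z geometry of C8=C9 fixes C9.
4. Ring A with C4 and C5 comes from a lactonic Ireland–Claisen rearrangement of δ-lactone 10 (anti-benzoyloxyallylation of enal 6, methacryloylation, ring-closing metathesis).
5. Order of ring formation: δ-lactone (temporary) → ring A → bridged eight-membered lactone (temporary) → ring B.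

Key step: step 13

Remark: the SMILES is read as the cis-fused isomer 2S,4R,5S,9R,10R (H-5, H-9, CH3-10, the C4 methyl and HO-2 on one face, called β; C6, C11 and the C4 carboxyl on the other, α), and the route is built for exactly this isomer.

**Route**

Step 1
Reactants: 1 acrolein; 2 benzoic anhydride
Product: 3 prop-2-ene-1,1-diyl dibenzoate
Conditions: FeCl3 (2 mol %), CH2Cl2, 0 → 25 °C
Reagents that add atoms: none
Why: Lewis-acid-catalysed acylal formation (addition of the anhydride across the aldehyde C=O) gives the gem-dibenzoate at the carbonyl carbon and leaves the vinyl group intact; no stereocentre is formed.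

Step 2
Reactants: 4 methyl 4-oxobutanoate; 5 2-(triphenyl-λ5-phosphanylidene)propanal
Product: 6 methyl (4E)-5-methyl-6-oxohex-4-enoate
Conditions: PhMe, 80 °C
Reagents that add atoms: none
Why: Wittig olefination with the stabilised formyl ylide should give the E-trisubstituted enal, and the conjugated aldehyde of the product is much less reactive towards the ylide than the saturated aldehyde 4.

Step 3
Reactants: 6 methyl (4E)-5-methyl-6-oxohex-4-enoate; 3 prop-2-ene-1,1-diyl dibenzoate
Product: 7 methyl (4E,6R,7S)-7-(benzoyloxy)-6-hydroxy-5-methylnona-4,8-dienoate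
Conditions: [Ir(cod)Cl]2 (2.5 mol %), SEGPHOS (5 mol %, enantiomer chosen for the 6R,7S adduct), 4-cyano-3-nitrobenzoic acid (10 mol %), K3PO4 (cat.), 2-propanol (2 equiv), THF, 60 °C
Reagents that add atoms: none
Why: Iridium-catalysed transfer-hydrogenative carbonyl allylation with an allylic gem-dicarboxylate: the (E)-configured (benzoyloxy)allyl iridium nucleophile adds through a closed chair transition state, which gives the anti relationship of C6–OH and C7–OBz, while the chiral bisphosphine selects the aldehyde face and so sets both centres (6R,7S) together.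

Step 4
Reactants: 7 methyl (4E,6R,7S)-7-(benzoyloxy)-6-hydroxy-5-methylnona-4,8-dienoate; 8 methacryloyl chloride
Product: 9 methyl (4E,6R,7S)-7-(benzoyloxy)-5-methyl-6-[(2-methylprop-2-enoyl)oxy]nona-4,8-dienoate
Conditions: Et3N, DMAP (cat.), CH2Cl2, −20 → 0 °C
Reagents that add atoms: none
Why: DMAP-catalysed O-acylation of the secondary allylic alcohol with the acid chloride at low temperature, which should outrun 1,2-benzoyl migration; no stereocentre is touched.

Step 5
Reactants: 9 methyl (4E,6R,7S)-7-(benzoyloxy)-5-methyl-6-[(2-methylprop-2-enoyl)oxy]nona-4,8-dienoate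
Product: 10 methyl (4E)-5-[(2R,3S)-3-(benzoyloxy)-5-methyl-6-oxo-3,6-dihydro-2H-pyran-2-yl]hex-4-enoate
Conditions: second-generation Grubbs catalyst RuCl2(=CHPh)(PCy3)(H2IMes) (5 mol %), CH2Cl2, 40 °C
Reagents that add atoms: none
Why: Ring-closing metathesis of the methacrylate with the vinyl group closes the six-membered α,β-unsaturated δ-lactone with loss of ethene, the trisubstituted side-chain alkene being too hindered to take part; the two stereocentres (alkenyl and benzoate trans on the ring) are unchanged.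

Step 6
Reactants: 10 methyl (4E)-5-[(2R,3S)-3-(benzoyloxy)-5-methyl-6-oxo-3,6-dihydro-2H-pyran-2-yl]hex-4-enoate
Product: 13 (1R,2S,5S)-5-(benzoyloxy)-2-(3-methoxy-3-oxopropyl)-1,3-dimethylcyclohex-3-ene-1-carboxylic acid, via silyl ketene acetal 11 (not isolated), via silyl ester 12 (not isolated)
Conditions: LiBH(s-Bu)3, THF, −78 °C; TBSCl, HMPA, −78 → 25 °C; PhMe, 110 °C; then 1 M HCl, THF, 0 °C
Reagents that add atoms: none
Why: Conjugate hydride addition and O-silylation give the cyclic silyl ketene acetal 11, whose lactonic Ireland–Claisen rearrangement through the ring-enforced boat transition state forms the C4–C5 bond and ring A: bond formation on the lactone face that carries the alkenyl group, the E alkene (arm cis to the new carboxyl) and the trans lactone (benzoate cis to the carboxyl) fix the quaternary C4 (1R) and C5 (2S) relative to the retained benzoate centre.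

Step 7
Reactants: 13 (1R,2S,5S)-5-(benzoyloxy)-2-(3-methoxy-3-oxopropyl)-1,3-dimethylcyclohex-3-ene-1-carboxylic acid
Product: 14 tert-butyl (1R,2S,5S)-5-(benzoyloxy)-2-(3-methoxy-3-oxopropyl)-1,3-dimethylcyclohex-3-ene-1-carboxylate
Conditions: t-BuOC(=NH)CCl3, BF3·OEt2 (cat.), cyclohexane/CH2Cl2, 25 °C
Reagents that add atoms: tert-butyl 2,2,2-trichloroacetimidate, CC(C)(C)OC(=N)C(Cl)(Cl)Cl
Why: Acid-catalysed O-alkylation of the carboxylic acid by the trichloroacetimidate (tert-butyl cation transfer to oxygen) esterifies the quaternary acid because its carbonyl carbon is not attacked; no stereocentre is touched.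

Step 8
Reactants: 14 tert-butyl (1R,2S,5S)-5-(benzoyloxy)-2-(3-methoxy-3-oxopropyl)-1,3-dimethylcyclohex-3-ene-1-carboxylate
Product: 15 3-[(1S,4S,6R)-6-(tert-butoxycarbonyl)-4-hydroxy-2,6-dimethylcyclohex-2-en-1-yl]propanoic acid
Conditions: LiOH, THF/MeOH/H2O, 0 → 25 °C; then 1 M HCl to pH 4
Reagents that add atoms: lithium hydroxide, [Li+].[OH-]
Why: Saponification: hydroxide cleaves the primary methyl ester and the benzoate, whereas the tert-butyl ester on the quaternary carbon is inert and is not expected to be attacked by the cis-1,3 hydroxyl either.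

Step 9
Reactants: 15 3-[(1S,4S,6R)-6-(tert-butoxycarbonyl)-4-hydroxy-2,6-dimethylcyclohex-2-en-1-yl]propanoic acid
Product: 17 tert-butyl (1S,6S,10R)-7,10-dimethyl-3-oxo-2-oxabicyclo[4.2.2]dec-7-ene-10-carboxylate, via mixed anhydride 16 (not isolated)
Conditions: 2,4,6-Cl3C6H2COCl, Et3N, THF, 25 °C; then slow addition to DMAP, PhMe (1 mM), 80 °C
Reagents that add atoms: none
Why: Yamaguchi macrolactonisation (mixed anhydride, DMAP acyl transfer, high dilution): the hydroxyl and the propanoate arm are cis-1,4 on ring A, so the acyl group can reach the oxygen once ring A adopts a boat, and the bridged eight-membered lactone closes with retention at the carbinol carbon.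

Step 10
Reactants: 18 geraniol
Product: 19 tert-butyl{[(2E)-3,7-dimethylocta-2,6-dien-1-yl]oxy}diphenylsilane
Conditions: TBDPSCl, imidazole, CH2Cl2, 25 °C
Reagents that add atoms: tert-butyl(chloro)diphenylsilane, CC(C)(C)[Si](Cl)(c1ccccc1)c1ccccc1
Why: Imidazole-mediated silylation of the primary allylic alcohol; a robust ether is needed because ester protecting groups would not survive step 13.

Step 11
Reactants: 19 tert-butyl{[(2E)-3,7-dimethylocta-2,6-dien-1-yl]oxy}diphenylsilane
Product: 21 (4E)-6-[(tert-butyldiphenylsilyl)oxy]-4-methylhex-4-enal, via epoxide 20 (not isolated)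
Conditions: mCPBA, CH2Cl2, −20 °C; then H5IO6, THF/H2O, 0 °C
Reagents that add atoms: 3-chloroperoxybenzoic acid, O=C(OO)c1cccc(Cl)c1
Why: Prilezhaev epoxidation is selective for the electron-rich remote trisubstituted alkene over the alkene that bears the allylic ether, and periodic acid then cleaves the epoxide oxidatively to the aldehyde and acetone without touching the E alkene.

Step 12
Reactants: 21 (4E)-6-[(tert-butyldiphenylsilyl)oxy]-4-methylhex-4-enal
Product: 22 tert-butyl{[(2E)-6,6-dibromo-3-methylhex-2-en-1-yl]oxy}diphenylsilane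
Conditions: P(OPh)3, Br2, Et3N, CH2Cl2, −78 → 0 °C
Reagents that add atoms: bromine, BrBr
Why: Deoxygenative gem-dibromination of the aldehyde by the triphenyl phosphite–bromine adduct (Appel-type activation of the carbonyl oxygen) under amine-buffered conditions that spare the alkene and the silyl ether.

Step 13
Reactants: 17 tert-butyl (1S,6S,10R)-7,10-dimethyl-3-oxo-2-oxabicyclo[4.2.2]dec-7-ene-10-carboxylate; 22 tert-butyl{[(2E)-6,6-dibromo-3-methylhex-2-en-1-yl]oxy}diphenylsilane
Product: 24 cis-fused ketone (labdane numbering): tert-butyl 4β,10β-dimethyl-8-oxo-9α-[(3E)-5-(tert-butyldiphenylsilyloxy)-3-methylpent-3-en-1-yl]-5βH,9βH-decal-1-ene-4α-carboxylate, via enol ether 23 (not isolated)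
Conditions: Zn, TiCl4, TMEDA, PbCl2 (cat.), THF, 25 °C; aq. K2CO3, filtration through basic Al2O3; then xylenes, 145 °C
Reagents that add atoms: none
Why: The zinc/titanium alkylidene generated from 22 olefinates the strained, unhindered lactone carbonyl of 17 (Takai–Utimoto alkylidenation of esters and lactones) to the Z enol ether 23, which on heating undergoes a concerted suprafacial [3,3] sigmatropic Claisen rearrangement through the array C9=C8–O–C2–C1=C10 in the geometry enforced by the bridge. The closest known reaction types are the Claisen rearrangement of lactone-derived alkylidene oxacycles and the lactonic ester-enolate Claisen ring contraction of bridged unsaturated lactones. Ring B is closed by formation of the C9–C10 bond with cleavage of the O–C2 bond, so that the eight-membered oxocane ring (O, C8, C7, C6, C5, C10, C1, C2) contracts by two atoms to the six-membered carbocycle C5–C6–C7–C8–C9–C10, the double bond moves to C1=C2 and C8 becomes the ketone. The quaternary centre C10 is controlled by the tether, because C9 can reach C10 only on the face of ring A that carries C6 at C5 and the oxygen at C2, which gives the cis ring fusion with the angular methyl on the opposite face. C9 is controlled by the enol ether geometry, since in the enforced transition state the substituent cis to oxygen ends up cis to C1 and trans to the angular methyl, so the Z isomer gives 9-H β and the side chain α. The step needs chemoselective olefination (secured by the hindered tert-butyl ester on a quaternary carbon and by the ring strain of the bridged lactone) and Z selectivity (the normal preference of this reagent for placing the alkyl group cis to the alkoxy oxygen), and it is driven by release of the strain of the bridged medium ring and formation of the C=O bond.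

Step 14
Reactants: 24 cis-fused ketone (C1=C2, 8-oxo)
Product: 26 2α-hydroxy-8-ketone: tert-butyl 2α-hydroxy-4β,10β-dimethyl-8-oxo-9α-[(3E)-5-(tert-butyldiphenylsilyloxy)-3-methylpent-3-en-1-yl]-5βH,9βH-decalin-4α-carboxylate, via alkylboronate 25 (not isolated)
Conditions: catecholborane, RhCl(PPh3)3 (3 mol %), THF, 25 °C; then H2O2, pH 7 phosphate buffer, 0 °C
Reagents that add atoms: hydrogen peroxide, OO
Why: Rhodium-catalysed hydroboration with catecholborane is faster at the cis-disubstituted ring alkene than at the ketone or the trisubstituted side-chain alkene, boron goes to C2 because C1 is neopentylic (next to quaternary C10), and oxidation occurs with retention; addition anti to the two β-axial methyl groups should give mainly the 2α-alcohol, but either C2 epimer is carried on because C2 becomes a ketone in step 16.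

Step 15
Reactants: 26 2α-hydroxy-8-ketone
Product: 27 tert-butyl 2α-hydroxy-4β,10β-dimethyl-8-methylidene-9α-[(3E)-5-(tert-butyldiphenylsilyloxy)-3-methylpent-3-en-1-yl]-5βH,9βH-decalin-4α-carboxylate
Conditions: Zn, CH2Br2, TiCl4, THF/CH2Cl2, 0 → 25 °C
Reagents that add atoms: dibromomethane, BrCBr
Why: Takai–Lombardo methylenation with the non-basic zinc/titanium methylene reagent converts the C8 ketone into the exocyclic alkene without epimerising the adjacent C9 centre and without attacking the tert-butyl ester; the free hydroxyl only consumes reagent.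

Step 16
Reactants: 27 2α-hydroxy-8-methylidene compound
Product: 28 tert-butyl 4β,10β-dimethyl-8-methylidene-2-oxo-9α-[(3E)-5-(tert-butyldiphenylsilyloxy)-3-methylpent-3-en-1-yl]-5βH,9βH-decalin-4α-carboxylate
Conditions: Dess–Martin periodinane, NaHCO3, CH2Cl2, 25 °C
Reagents that add atoms: none
Why: Dess–Martin oxidation of the secondary alcohol under buffered, non-epimerising conditions gives the C2 ketone and thereby removes the C2 configuration set in step 14.

Step 17
Reactants: 28 2-ketone
Product: 29 tert-butyl 2β-hydroxy-4β,10β-dimethyl-8-methylidene-9α-[(3E)-5-(tert-butyldiphenylsilyloxy)-3-methylpent-3-en-1-yl]-5βH,9βH-decalin-4α-carboxylate (2S)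
Conditions: LiBH(s-Bu)3, THF, −78 °C; then H2O
Reagents that add atoms: none
Why: Ketone reduction with a bulky borohydride: in the chair of ring A that avoids the severe interactions of the alternative chair, the methyl groups on C4 and C10 are both axial on the β face and flank the carbonyl, so hydride is delivered from the α face and the axial 2β-alcohol (2S) should result.

Step 18
Reactants: 29 2β-alcohol silyl ether
Product: 30 tert-butyl 2β-hydroxy-9α-[(3E)-5-hydroxy-3-methylpent-3-en-1-yl]-4β,10β-dimethyl-8-methylidene-5βH,9βH-decalin-4α-carboxylate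
Conditions: Bu4NF, THF, 25 °C
Reagents that add atoms: none
Why: Fluoride-induced cleavage of the primary silyl ether (strong Si–F bond); the tert-butyl ester, the secondary alcohol and the alkenes are inert.

Step 19
Reactants: 30 allylic alcohol
Product: 31 tert-butyl 2β-hydroxy-4β,10β-dimethyl-8-methylidene-9α-[(3E)-3-methyl-5-oxopent-3-en-1-yl]-5βH,9βH-decalin-4α-carboxylate
Conditions: MnO2, CH2Cl2, 25 °C
Reagents that add atoms: none
Why: MnO2 oxidises only the allylic primary alcohol, giving the E enal, while the saturated secondary 2-hydroxyl is untouched.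

Step 20
Reactants: 31 enal
Product: 32 (2E)-5-[(4α-tert-butoxycarbonyl)-2β-hydroxy-4β,10β-dimethyl-8-methylidene-5βH,9βH-decalin-9α-yl]-3-methylpent-2-enoic acid
Conditions: NaClO2, NaH2PO4, 2-methylbut-2-ene, t-BuOH/H2O, 25 °C
Reagents that add atoms: sodium chlorite, [Na+].[O-]Cl=O
Why: Pinnick oxidation (chlorite) of the enal to the enoic acid, with 2-methylbut-2-ene as hypochlorite scavenger so that the alkenes and the E geometry are preserved.

Step 21
Reactants: 32 enoic acid tert-butyl ester
Product: 34 (1R,3S,4aR,5R,8aS)-5-[(3E)-4-carboxy-3-methylbut-3-en-1-yl]-3-hydroxy-1,4a-dimethyl-6-methylidenedecahydronaphthalene-1-carboxylic acid (target), via tris(trimethylsilyl) derivative 33 (not isolated)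
Conditions: Me3SiOTf, 2,6-lutidine, CH2Cl2, 0 °C; then H2O, citric acid
Reagents that add atoms: none
Why: Silyl-triflate-mediated cleavage of the tert-butyl ester (O-silylation, loss of 2-methylpropene) under lutidine-buffered, non-protic conditions that should not isomerise the exocyclic alkene; aqueous work-up hydrolyses the silyl esters and the silyl ether of 33 to the hydroxy diacid.

**Compound list**

1 | prop-2-enal (acrolein) | C=CC=O | starting material
2 | benzoic anhydride | O=C(OC(=O)c1ccccc1)c1ccccc1 | starting material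
3 | prop-2-ene-1,1-diyl dibenzoate | C=CC(OC(=O)c1ccccc1)OC(=O)c1ccccc1 | intermediate
4 | methyl 4-oxobutanoate | COC(=O)CCC=O | starting material
5 | 2-(triphenyl-λ5-phosphanylidene)propanal | CC(C=O)=P(c1ccccc1)(c1ccccc1)c1ccccc1 | starting material
6 | methyl (4E)-5-methyl-6-oxohex-4-enoate | O=C/C(C)=C/CCC(=O)OC | intermediate
7 | methyl (4E,6R,7S)-7-(benzoyloxy)-6-hydroxy-5-methylnona-4,8-dienoate | C=C[C@H](OC(=O)c1ccccc1)[C@H](O)/C(C)=C/CCC(=O)OC | intermediate
8 | 2-methylprop-2-enoyl chloride (methacryloyl chloride) | C=C(C)C(=O)Cl | starting material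
9 | methyl (4E,6R,7S)-7-(benzoyloxy)-5-methyl-6-[(2-methylprop-2-enoyl)oxy]nona-4,8-dienoate | C=C[C@H](OC(=O)c1ccccc1)[C@H](OC(=O)C(C)=C)/C(C)=C/CCC(=O)OC | intermediate
10 | methyl (4E)-5-[(2R,3S)-3-(benzoyloxy)-5-methyl-6-oxo-3,6-dihydro-2H-pyran-2-yl]hex-4-enoate | CC1=C[C@H](OC(=O)c2ccccc2)[C@@H](/C(C)=C/CCC(=O)OC)OC1=O | intermediate
11 | methyl (4E)-5-[(2R,3S)-3-(benzoyloxy)-6-(tert-butyldimethylsilyloxy)-5-methyl-3,4-dihydro-2H-pyran-2-yl]hex-4-enoate (silyl ketene acetal) | C/C(=C\CCC(=O)OC)[C@H]1OC(O[Si](C)(C)C(C)(C)C)=C(C)C[C@@H]1OC(=O)c1ccccc1 | intermediate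
12 | tert-butyldimethylsilyl (1R,2S,5S)-5-(benzoyloxy)-2-(3-methoxy-3-oxopropyl)-1,3-dimethylcyclohex-3-ene-1-carboxylate | COC(=O)CC[C@H]1C(C)=C[C@@H](OC(=O)c2ccccc2)C[C@@]1(C)C(=O)O[Si](C)(C)C(C)(C)C | intermediate
13 | (1R,2S,5S)-5-(benzoyloxy)-2-(3-methoxy-3-oxopropyl)-1,3-dimethylcyclohex-3-ene-1-carboxylic acid | COC(=O)CC[C@H]1C(C)=C[C@@H](OC(=O)c2ccccc2)C[C@@]1(C)C(=O)O | intermediate
14 | tert-butyl (1R,2S,5S)-5-(benzoyloxy)-2-(3-methoxy-3-oxopropyl)-1,3-dimethylcyclohex-3-ene-1-carboxylate | COC(=O)CC[C@H]1C(C)=C[C@@H](OC(=O)c2ccccc2)C[C@@]1(C)C(=O)OC(C)(C)C | intermediate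
15 | 3-[(1S,4S,6R)-6-(tert-butoxycarbonyl)-4-hydroxy-2,6-dimethylcyclohex-2-en-1-yl]propanoic acid | OC(=O)CC[C@H]1C(C)=C[C@@H](O)C[C@@]1(C)C(=O)OC(C)(C)C | intermediate
16 | mixed anhydride of 15 with 2,4,6-trichlorobenzoic acid | O=C(OC(=O)c1c(Cl)cc(Cl)cc1Cl)CC[C@H]1C(C)=C[C@@H](O)C[C@@]1(C)C(=O)OC(C)(C)C | intermediate
17 | tert-butyl (1S,6S,10R)-7,10-dimethyl-3-oxo-2-oxabicyclo[4.2.2]dec-7-ene-10-carboxylate | O=C1CC[C@H]2C(C)=C[C@@H](O1)C[C@@]2(C)C(=O)OC(C)(C)C | intermediate
18 | geraniol, (2E)-3,7-dimethylocta-2,6-dien-1-ol | CC(C)=CCC/C(C)=C/CO | starting material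
19 | tert-butyl{[(2E)-3,7-dimethylocta-2,6-dien-1-yl]oxy}diphenylsilane | CC(C)=CCC/C(C)=C/CO[Si](c1ccccc1)(c1ccccc1)C(C)(C)C | intermediate
20 | 6,7-epoxide of 19 (epoxide carbon racemic) | CC1(C)OC1CC/C(C)=C/CO[Si](c1ccccc1)(c1ccccc1)C(C)(C)C | intermediate
21 | (4E)-6-[(tert-butyldiphenylsilyl)oxy]-4-methylhex-4-enal | O=CCC/C(C)=C/CO[Si](c1ccccc1)(c1ccccc1)C(C)(C)C | intermediate
22 | tert-butyl{[(2E)-6,6-dibromo-3-methylhex-2-en-1-yl]oxy}diphenylsilane | BrC(Br)CC/C(C)=C/CO[Si](c1ccccc1)(c1ccccc1)C(C)(C)C | intermediate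
23 | tert-butyl (1S,3Z,6S,10R)-3-[(4E)-6-(tert-butyldiphenylsilyloxy)-4-methylhex-4-en-1-ylidene]-7,10-dimethyl-2-oxabicyclo[4.2.2]dec-7-ene-10-carboxylate | CC(C)(C)[Si](c1ccccc1)(c1ccccc1)OC/C=C(\C)CC/C=C1\O[C@@H]2C=C(C)[C@H](CC1)[C@](C)(C(=O)OC(C)(C)C)C2 | intermediate
24 | cis-fused ketone: tert-butyl 4β,10β-dimethyl-8-oxo-9α-[(3E)-5-(tert-butyldiphenylsilyloxy)-3-methylpent-3-en-1-yl]-5βH,9βH-decal-1-ene-4α-carboxylate (labdane numbering) | O=C1CC[C@H]2[C@](C)(C=CC[C@@]2(C)C(=O)OC(C)(C)C)[C@@H]1CC/C(C)=C/CO[Si](c1ccccc1)(c1ccccc1)C(C)(C)C | intermediate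
25 | 2α-(1,3,2-benzodioxaborol-2-yl)-1,2-dihydro derivative of 24 | O=C1CC[C@H]2[C@](C)(C[C@@H](B3Oc4ccccc4O3)C[C@@]2(C)C(=O)OC(C)(C)C)[C@@H]1CC/C(C)=C/CO[Si](c1ccccc1)(c1ccccc1)C(C)(C)C | intermediate
26 | tert-butyl 2α-hydroxy-4β,10β-dimethyl-8-oxo-9α-[(3E)-5-(tert-butyldiphenylsilyloxy)-3-methylpent-3-en-1-yl]-5βH,9βH-decalin-4α-carboxylate | O=C1CC[C@H]2[C@](C)(C[C@@H](O)C[C@@]2(C)C(=O)OC(C)(C)C)[C@@H]1CC/C(C)=C/CO[Si](c1ccccc1)(c1ccccc1)C(C)(C)C | intermediate
27 | tert-butyl 2α-hydroxy-4β,10β-dimethyl-8-methylidene-9α-[(3E)-5-(tert-butyldiphenylsilyloxy)-3-methylpent-3-en-1-yl]-5βH,9βH-decalin-4α-carboxylate | C=C1CC[C@H]2[C@](C)(C[C@@H](O)C[C@@]2(C)C(=O)OC(C)(C)C)[C@@H]1CC/C(C)=C/CO[Si](c1ccccc1)(c1ccccc1)C(C)(C)C | intermediate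
28 | tert-butyl 4β,10β-dimethyl-8-methylidene-2-oxo-9α-[(3E)-5-(tert-butyldiphenylsilyloxy)-3-methylpent-3-en-1-yl]-5βH,9βH-decalin-4α-carboxylate | C=C1CC[C@H]2[C@](C)(CC(=O)C[C@@]2(C)C(=O)OC(C)(C)C)[C@@H]1CC/C(C)=C/CO[Si](c1ccccc1)(c1ccccc1)C(C)(C)C | intermediate
29 | tert-butyl 2β-hydroxy-4β,10β-dimethyl-8-methylidene-9α-[(3E)-5-(tert-butyldiphenylsilyloxy)-3-methylpent-3-en-1-yl]-5βH,9βH-decalin-4α-carboxylate (2S) | C=C1CC[C@H]2[C@](C)(C[C@H](O)C[C@@]2(C)C(=O)OC(C)(C)C)[C@@H]1CC/C(C)=C/CO[Si](c1ccccc1)(c1ccccc1)C(C)(C)C | intermediate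
30 | tert-butyl 2β-hydroxy-9α-[(3E)-5-hydroxy-3-methylpent-3-en-1-yl]-4β,10β-dimethyl-8-methylidene-5βH,9βH-decalin-4α-carboxylate | C=C1CC[C@H]2[C@](C)(C[C@H](O)C[C@@]2(C)C(=O)OC(C)(C)C)[C@@H]1CC/C(C)=C/CO | intermediate
31 | tert-butyl 2β-hydroxy-4β,10β-dimethyl-8-methylidene-9α-[(3E)-3-methyl-5-oxopent-3-en-1-yl]-5βH,9βH-decalin-4α-carboxylate | C=C1CC[C@H]2[C@](C)(C[C@H](O)C[C@@]2(C)C(=O)OC(C)(C)C)[C@@H]1CC/C(C)=C/C=O | intermediate
32 | (2E)-5-[4α-(tert-butoxycarbonyl)-2β-hydroxy-4β,10β-dimethyl-8-methylidene-5βH,9βH-decalin-9α-yl]-3-methylpent-2-enoic acid | C=C1CC[C@H]2[C@](C)(C[C@H](O)C[C@@]2(C)C(=O)OC(C)(C)C)[C@@H]1CC/C(C)=C/C(=O)O | intermediate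
33 | tris(trimethylsilyl) derivative of the target (2-O-silyl ether, both silyl esters) | C=C1CC[C@H]2[C@](C)(C[C@H](O[Si](C)(C)C)C[C@@]2(C)C(=O)O[Si](C)(C)C)[C@@H]1CC/C(C)=C/C(=O)O[Si](C)(C)C | intermediate
34 | (1R,3S,4aR,5R,8aS)-5-[(3E)-4-carboxy-3-methylbut-3-en-1-yl]-3-hydroxy-1,4a-dimethyl-6-methylidenedecahydronaphthalene-1-carboxylic acid | C=C1CC[C@H]2[C@](C)(C[C@H](O)C[C@@]2(C)C(=O)O)[C@@H]1CC/C(C)=C/C(=O)O | target

**Step count and risks**

Total step count: 21. Longest linear sequence: 17 steps (steps 2–9 and 13–21, from methyl 4-oxobutanoate 4).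

The three steps most likely to fail:

Step 13 (alkylidenation and Claisen ring contraction). What may go wrong: loss of Z/E control in the alkylidenation (which would scramble C9), competing olefination of the tert-butyl ester, or decomposition of the acid-labile bridged enol ether before it rearranges. Fallback, setting out from lactone 17: aldehyde 21 is reduced with NaBH4 to (4E)-6-[(tert-butyldiphenylsilyl)oxy]-4-methylhex-4-en-1-ol F1 and converted with I2, PPh3 and imidazole into the primary iodide F2. Lithium–iodine exchange (t-BuLi, Et2O, −78 °C) and addition of the alkyllithium to 17 at −78 °C should stop at the tetrahedral adduct and give, after work-up, the hydroxy ketone F3. Heating F3 with pyridinium p-toluenesulfonate (cat.) in xylenes over molecular sieves should dehydrate the derived bridged lactol to the same enol ether 23 and deliver ketone 24, where the route is rejoined. The endocyclic enol ether isomer has no feasible rearrangement and should drain back through the exocyclic one. The price is equilibrium instead of kinetic control of the enol ether geometry, so a C9 epimer may have to be separated.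

Step 9 (lactonisation). What may go wrong: intermolecular esterification (diolide and oligomer formation) outrunning closure of the strained bridged eight-membered ring. Fallback, setting out from hydroxy acid 15: the acid is converted (MeNHOMe·HCl, EDC, i-Pr2NEt) into the Weinreb amide F4. With two equivalents of the alkyllithium made from iodide F2 this gives the hydroxy ketone F3 directly. The acid-catalysed dehydrative Claisen ring contraction described above then returns to ketone 24, so that neither lactone 17 nor the alkylidenation is needed.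

Step 14 (hydroboration). What may go wrong: reduction of the C8 ketone by the borane, sluggish reaction of the hindered ring alkene, or incomplete regiocontrol between C1 and C2. Fallback, setting out from ketone 24: NaBH4 gives the C8 alcohol F5 (either epimer). Disiamylborane followed by H2O2/NaHCO3 hydroborates only the cis-disubstituted ring alkene and gives the diol F6. Dess–Martin oxidation gives the 2,8-dione F7. LiBH(s-Bu)3 (1 equiv, −78 °C) reduces the less hindered C2 ketone from the α face to the 2β-hydroxy-8-ketone F8. Zn/CH2Br2/TiCl4 methylenation then returns to alcohol 29.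

Further compounds
F1 | step 13 | (4E)-6-[(tert-butyldiphenylsilyl)oxy]-4-methylhex-4-en-1-ol | OCCC/C(C)=C/CO[Si](c1ccccc1)(c1ccccc1)C(C)(C)C
F2 | step 13 | tert-butyl{[(2E)-6-iodo-3-methylhex-2-en-1-yl]oxy}diphenylsilane | ICCC/C(C)=C/CO[Si](c1ccccc1)(c1ccccc1)C(C)(C)C
F3 | step 13 | tert-butyl (1R,2S,5S)-2-[(7E)-9-(tert-butyldiphenylsilyloxy)-7-methyl-3-oxonon-7-en-1-yl]-5-hydroxy-1,3-dimethylcyclohex-3-ene-1-carboxylate | CC(C)(C)[Si](c1ccccc1)(c1ccccc1)OC/C=C(\C)CCCC(=O)CC[C@H]1C(C)=C[C@@H](O)C[C@@]1(C)C(=O)OC(C)(C)C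
F4 | step 9 | tert-butyl (1R,2S,5S)-5-hydroxy-2-{3-[methoxy(methyl)amino]-3-oxopropyl}-1,3-dimethylcyclohex-3-ene-1-carboxylate | CON(C)C(=O)CC[C@H]1C(C)=C[C@@H](O)C[C@@]1(C)C(=O)OC(C)(C)C
F5 | step 14 | 8-hydroxy analogue of ketone 24 (C8 epimers) | OC1CC[C@H]2[C@](C)(C=CC[C@@]2(C)C(=O)OC(C)(C)C)[C@@H]1CC/C(C)=C/CO[Si](c1ccccc1)(c1ccccc1)C(C)(C)C
F6 | step 14 | 2α,8-dihydroxy compound (C8 epimers) | OC1CC[C@H]2[C@](C)(C[C@@H](O)C[C@@]2(C)C(=O)OC(C)(C)C)[C@@H]1CC/C(C)=C/CO[Si](c1ccccc1)(c1ccccc1)C(C)(C)C
F7 | step 14 | 2,8-dione | O=C1CC[C@H]2[C@](C)(CC(=O)C[C@@]2(C)C(=O)OC(C)(C)C)[C@@H]1CC/C(C)=C/CO[Si](c1ccccc1)(c1ccccc1)C(C)(C)C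
F8 | step 14 | 2β-hydroxy-8-ketone | O=C1CC[C@H]2[C@](C)(C[C@H](O)C[C@@]2(C)C(=O)OC(C)(C)C)[C@@H]1CC/C(C)=C/CO[Si](c1ccccc1)(c1ccccc1)C(C)(C)C
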